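**Retrosynthetic overview**

1. Numbering follows chroman-2-one (O1, C2=O, C3H2, C4, C4a to C8a); ring A is the carbocycle, ring B the lactone. The last disconnection removes the two prenyl groups at C8, the only unsubstituted carbon of ring A, and leads back to an aromatic lactone.
2. Key disconnection: C2–C3 of ring B. An enantioselective palladium-hydride isomerisation of an aryl formate onto an ortho 1-phenylethenyl group (intramolecular hydroesterification) closes ring B, keeps every atom of the precursor and sets C4.
3. Enabling feature: C3 is a bare CH2 between the lactone carbonyl and C4, which carries H, phenyl and C4a of ring A, and C2 hangs on O1, the ring-A oxygen ortho to C4a and para to the ketone. This is the pattern left when a formyl C–H bond on O1 adds across a C4=C3H2 1,1-diarylethene.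
4. The formate precursor comes from phloroglucinol by Friedel–Crafts acylation with (R)-2-methylbutanoyl chloride, Markovnikov hydroarylation of phenylacetylene and selective O-formylation.
5. Ring order: ring A is bought as phloroglucinol, ring B closes in the key step, ring A is dearomatised in the last step.

Key step: step 5

Remark: the target is read as 4S with an (R)-2-methylbutanoyl group; enantiopure (R)-2-methylbutanoic acid is taken as a commercial starting material.
Remark: the sense of induction of the bisphosphine in step 5 cannot be predicted with certainty; the ligand enantiomer is chosen so that the 4S lactone is favoured.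

**Step 1**
Reactants: 1 (R)-2-methylbutanoic acid
Product: 2 (R)-2-methylbutanoyl chloride
Conditions: (COCl)2 (1.2 equiv), DMF (cat.), CH2Cl2, 0 °C → rt; distillation
Reagents that add atoms: oxalyl chloride, O=C(Cl)C(Cl)=O
Why: Acid chloride formation through catalytic chloroiminium (Vilsmeier-type) activation runs cold and without base at the carboxyl group only, so the α-stereocentre of 1 should pass into 2 unchanged.

**Step 2**
Reactants: 2 (R)-2-methylbutanoyl chloride; 3 phloroglucinol (benzene-1,3,5-triol)
Product: 4 (2R)-2-methyl-1-(2,4,6-trihydroxyphenyl)butan-1-one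
Conditions: AlCl3 (3.5 equiv), PhNO2/CH2Cl2, 0 °C → rt; ice/1 M HCl
Reagents that add atoms: none
Why: Friedel–Crafts C-acylation of the symmetrical, strongly nucleophilic triol should stop at the monoketone because the aluminium-chelated product is deactivated, and the mild temperature should leave the α-stereocentre intact.

**Step 3**
Reactants: 4 (2R)-2-methyl-1-(2,4,6-trihydroxyphenyl)butan-1-one; 5 phenylacetylene
Product: 6 (2R)-2-methyl-1-[2,4,6-trihydroxy-3-(1-phenylethenyl)phenyl]butan-1-one
Conditions: In(OTf)3 (5 mol %), MeNO2, 40 °C, 5 added slowly by syringe pump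
Reagents that add atoms: none
Why: Lewis-acid-catalysed Markovnikov hydroarylation of an arylacetylene (Friedel–Crafts alkenylation) is a pure addition in which one of the two equivalent free ring carbons of 4 attacks the internal alkyne carbon to give the 1,1-diarylethene; slow addition keeps the alkyne scarce so that it should be consumed by 4 before it can alkenylate the product a second time, and no stereocentre is formed.

**Step 4**
Reactants: 6 (2R)-2-methyl-1-[2,4,6-trihydroxy-3-(1-phenylethenyl)phenyl]butan-1-one
Product: 7 3,5-dihydroxy-4-[(2R)-2-methylbutanoyl]-2-(1-phenylethenyl)phenyl formate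
Conditions: HCO2H (1.05 equiv), DCC (1.05 equiv), EtOAc, 0 °C; filtration, evaporation, used crude
Reagents that add atoms: formic acid, O=CO
Why: Carbodiimide esterification (active aryl ester formation) should formylate the hydroxyl para to the ketone, which is the most acidic one and the least engaged in hydrogen bonding to the carbonyl group, and the absence of an amine base avoids base-induced loss of CO from the aryl formate.

**Step 5**
Reactants: 7 3,5-dihydroxy-4-[(2R)-2-methylbutanoyl]-2-(1-phenylethenyl)phenyl formate
Product: 8 (4S)-5,7-dihydroxy-6-[(2R)-2-methylbutanoyl]-4-phenyl-3,4-dihydro-2H-chromen-2-one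
Conditions: Pd(OAc)2 (5 mol %), DTBM-SEGPHOS (6 mol %, the enantiomer found by trial to give the 4S lactone), toluene (0.05 M), 80 °C, sealed tube, Ar
Reagents that add atoms: none
Why: Palladium-hydride hydroesterification with the formate of 7 as built-in source of both carbonyl and hydride: zerovalent palladium (from Pd(OAc)2 and the phosphine) takes up the formyl group as an aryloxy(hydrido)palladium carbonyl, the Pd–H adds across the 1,1-diarylethene with hydrogen on the internal carbon and palladium on the CH2 terminus, and the oxygen-bound acyl carbon is then joined to that CH2 with return of zerovalent palladium, the sealed vessel keeping any transiently released CO available. The closest known reactions are the palladium-catalysed asymmetric cyclocarbonylation of 2-(1-arylvinyl)phenols to 4-aryl-3,4-dihydrocoumarins and hydroesterifications that use aryl formates in place of CO gas. Ring B closes as a six-membered lactone in a formal 6-endo-trig sense, the acyl carbon ending on the terminal alkene carbon, since the five-membered alternative would put palladium on a fully substituted, doubly benzylic carbon. The C4 stereocentre is created in the Pd–H insertion under catalyst control by the C2-symmetric bisphosphine, which tells the flat phenyl group from the twisted, fully substituted ring A, and the distant side-chain centre should have no say. The step needs anti-Markovnikov regioselectivity, secured by the 1,1-disubstitution of the alkene, enantioface selectivity, secured by the ligand, and closure on the formylated oxygen (the later O1) instead of the hydroxyl between ketone and vinyl group, secured because the formyl group already sits on that oxygen and the competing hydroxyl is held in the hydrogen bond to the ketone.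

**Step 6**
Reactants: 8 (4S)-5,7-dihydroxy-6-[(2R)-2-methylbutanoyl]-4-phenyl-3,4-dihydro-2H-chromen-2-one
Product: 10 (4S)-5-hydroxy-6-[(2R)-2-methylbutanoyl]-8,8-bis(3-methylbut-2-en-1-yl)-4-phenyl-3,4-dihydro-2H-chromene-2,7(8H)-dione (the target), via 8-prenyl lactone 9 (not isolated)
Conditions: NaH (2.1 equiv), toluene, 0 °C; prenyl bromide (2.2 equiv), 0 °C → rt; aq. NH4Cl
Reagents that add atoms: prenyl bromide (1-bromo-3-methylbut-2-ene), CC(C)=CCBr
Why: Base-mediated dearomative C-alkylation of an acylphloroglucinol (lupulone-type gem-diprenylation): the sodium phenoxide reacts in the non-polar solvent as a tight ion pair at carbon, C8 is the only unsubstituted ring carbon and lies between two oxygens, so the first prenyl group should give 9 and the second, at the same carbon, should dearomatise ring A to 10, while the absence of water and of a nucleophilic base spares the lactone and leaves both stereocentres untouched.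

**Compound list**

1 | (R)-2-methylbutanoic acid | CC[C@@H](C)C(=O)O | starting material
2 | (R)-2-methylbutanoyl chloride | CC[C@@H](C)C(=O)Cl | intermediate
3 | phloroglucinol (benzene-1,3,5-triol) | Oc1cc(O)cc(O)c1 | starting material
4 | (2R)-2-methyl-1-(2,4,6-trihydroxyphenyl)butan-1-one | CC[C@@H](C)C(=O)c1c(O)cc(O)cc1O | intermediate
5 | phenylacetylene | C#Cc1ccccc1 | starting material
6 | (2R)-2-methyl-1-[2,4,6-trihydroxy-3-(1-phenylethenyl)phenyl]butan-1-one | CC[C@@H](C)C(=O)c1c(O)cc(O)c(C(=C)c2ccccc2)c1O | intermediate
7 | 3,5-dihydroxy-4-[(2R)-2-methylbutanoyl]-2-(1-phenylethenyl)phenyl formate | CC[C@@H](C)C(=O)c1c(O)cc(OC=O)c(C(=C)c2ccccc2)c1O | intermediate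
8 | (4S)-5,7-dihydroxy-6-[(2R)-2-methylbutanoyl]-4-phenyl-3,4-dihydro-2H-chromen-2-one | CC[C@@H](C)C(=O)c1c(O)c2c(OC(=O)C[C@H]2c2ccccc2)cc1O | intermediate
9 | (4S)-5,7-dihydroxy-6-[(2R)-2-methylbutanoyl]-8-(3-methylbut-2-en-1-yl)-4-phenyl-3,4-dihydro-2H-chromen-2-one (8-prenyl lactone) | CC[C@@H](C)C(=O)c1c(O)c2c(OC(=O)C[C@H]2c2ccccc2)c(CC=C(C)C)c1O | intermediate
10 | (4S)-5-hydroxy-6-[(2R)-2-methylbutanoyl]-8,8-bis(3-methylbut-2-en-1-yl)-4-phenyl-3,4-dihydro-2H-chromene-2,7(8H)-dione | CC[C@@H](C)C(=O)C1=C(O)C2=C(OC(=O)C[C@H]2c2ccccc2)C(CC=C(C)C)(CC=C(C)C)C1=O | target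

**Step count and risks**

Total step count: 6. Longest linear sequence: 6 steps (from compound 1).

Steps most likely to fail:

Step 5. Loss of CO from the formate may outrun its capture, returning the free phenol. Enantioface discrimination at the hindered alkene may also be insufficient, and some closure may leak to the other ortho oxygen. Fallback (sets out from compound 4, returns at compound 8): the hydroxyl para to the ketone is esterified with propiolic acid (DCC, EtOAc, 0 °C) to 3,5-dihydroxy-4-[(2R)-2-methylbutanoyl]phenyl prop-2-ynoate F1. Intramolecular alkyne hydroarylation (Pd(OAc)2 cat., CF3CO2H/CH2Cl2, rt) should then give 5,7-dihydroxy-6-[(2R)-2-methylbutanoyl]-2H-chromen-2-one F2. Rhodium-catalysed asymmetric 1,4-addition of phenylboronic acid (Rh(acac)(C2H4)2, (S)-SEGPHOS, dioxane/H2O, 60 °C; Hayashi–Miyaura reaction) sets C4 and returns to compound 8.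

Step 6. O-alkylation may compete with C-alkylation, and acyl transfer from the lactone to a phenoxide of another molecule may lead to oligomers. Fallback (sets out from compound 8, returns at compound 10): the lactone is opened on purpose with aqueous KOH at 0 °C to the salt of (3S)-3-{2,4,6-trihydroxy-3-[(2R)-2-methylbutanoyl]phenyl}-3-phenylpropanoic acid F3. This salt is C-diprenylated in the same aqueous base with prenyl bromide at 0 °C (classical aqueous conditions) and acidified to (3S)-3-{2,6-dihydroxy-5-[(2R)-2-methylbutanoyl]-3,3-bis(3-methylbut-2-en-1-yl)-4-oxocyclohexa-1,5-dien-1-yl}-3-phenylpropanoic acid F4. Carbodiimide lactonisation (EDC·HCl, CH2Cl2, 0 °C) should then close ring B to compound 10. It is expected to close on the free enol oxygen next to the quaternary carbon, because the other enol is held in the hydrogen bond to the ketone.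

Step 3. Over-reaction in the acidic medium is the risk: a second alkenylation at the remaining free ring carbon, or cation-driven oligomerisation of the acid-sensitive diarylethene. Fallback (sets out from compound 4, returns at compound 6): monoiodination (N-iodosuccinimide, MeCN, 0 °C) should give (2R)-1-(2,4,6-trihydroxy-3-iodophenyl)-2-methylbutan-1-one F5. Suzuki–Miyaura coupling with 1-phenylvinylboronic acid pinacol ester (Pd(OAc)2, SPhos, K3PO4, dioxane/H2O, 60 °C) introduces the alkene without acid and returns to compound 6.

**Further compounds**

F1 | step 5 | 3,5-dihydroxy-4-[(2R)-2-methylbutanoyl]phenyl prop-2-ynoate | CC[C@@H](C)C(=O)c1c(O)cc(OC(=O)C#C)cc1O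
F2 | step 5 | 5,7-dihydroxy-6-[(2R)-2-methylbutanoyl]-2H-chromen-2-one | CC[C@@H](C)C(=O)c1c(O)c2c(OC(=O)C=C2)cc1O
F3 | step 6 | (3S)-3-{2,4,6-trihydroxy-3-[(2R)-2-methylbutanoyl]phenyl}-3-phenylpropanoic acid | CC[C@@H](C)C(=O)c1c(O)cc(O)c([C@@H](CC(=O)O)c2ccccc2)c1O
F4 | step 6 | (3S)-3-{2,6-dihydroxy-5-[(2R)-2-methylbutanoyl]-3,3-bis(3-methylbut-2-en-1-yl)-4-oxocyclohexa-1,5-dien-1-yl}-3-phenylpropanoic acid | CC[C@@H](C)C(=O)C1=C(O)C([C@@H](CC(=O)O)c2ccccc2)=C(O)C(CC=C(C)C)(CC=C(C)C)C1=O
F5 | step 3 | (2R)-1-(2,4,6-trihydroxy-3-iodophenyl)-2-methylbutan-1-one | CC[C@@H](C)C(=O)c1c(O)cc(O)c(I)c1O
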